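**Retrosynthetic overview**
- The target comes from global desilylation of a bis-silyl enone; the enone is made by acylating an (E)-vinyllithium (from 2-methylbut-3-yn-2-ol) with a tertiary anilide.
- Key bond: the side-chain CH2–CH(CH3) bond, formed by nickel hydride-catalysed radical hydroalkylation of a 2-allyl oxepane with racemic 2-bromo-N-methyl-N-phenylpropanamide; this step also sets the (R)-methyl centre.
- The oxepane is the only ring and is closed by a 7-exo Williamson etherification (ring O to allylic CH2); the tertiary alcohol and the allyl group come from vinyl-cuprate opening of a 2,2-disubstituted epoxide.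
- The acyclic precursor comes from a B-alkyl Suzuki coupling of a hydroborated epoxy vinyl carbinol with a (Z)-vinyl iodide made from 2-butyne-1,4-diol; this fixes the E exocyclic alkene.
- The epoxy vinyl carbinol comes from Sharpless kinetic-resolution epoxidation of the methacrolein/vinyl Grignard adduct, which sets both ring stereocentres.

Assumption: vinylmagnesium bromide is bought as its THF solution and counted as a starting material, and the antipode of the bis(oxazoline) ligand in step 10 is the one that delivers the (R)-amide.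

**Step 1**
Reactants: 1 methacrolein; 2 vinylmagnesium bromide
Product: 3 rac-2-methylpenta-1,4-dien-3-ol
Conditions: THF, −78 to 0 °C; then H2O
Reagents that add atoms: none
Why: Grignard 1,2-addition to the enal carbonyl gives the racemic bis-allylic carbinol, whose stereocentre is resolved in step 2.

**Step 2**
Reactants: 3 rac-2-methylpenta-1,4-dien-3-ol
Product: 4 (R)-1-[(S)-2-methyloxiran-2-yl]prop-2-en-1-ol
Conditions: Ti(OiPr)4, D-(−)-diisopropyl tartrate, t-BuOOH (0.55 equiv), 4 Å MS, CH2Cl2, −20 °C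
Reagents that add atoms: tert-butyl hydroperoxide, CC(C)(C)OO
Why: Sharpless kinetic-resolution epoxidation, in which the (R)-carbinol is the matched enantiomer and its more nucleophilic 1,1-disubstituted alkene is epoxidised to the erythro (S)-epoxide (fixing both future ring stereocentres), while the (S)-carbinol, matched only for its sluggish vinyl group, stays behind and is removed.

**Step 3**
Reactants: 4 (R)-1-[(S)-2-methyloxiran-2-yl]prop-2-en-1-ol
Product: 5 tert-butyldimethyl{(1R)-1-[(2S)-2-methyloxiran-2-yl]prop-2-enyloxy}silane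
Conditions: TBSCl, imidazole, DMF, 0 °C to rt
Reagents that add atoms: tert-butyldimethylsilyl chloride, CC(C)(C)[Si](C)(C)Cl
Why: Standard silylation protects the secondary alcohol for the hydroboration and base steps and keeps it out of the later ring closure, without touching a stereocentre.

**Step 4**
Reactants: 6 2-butyne-1,4-diol
Product: 7 4-(tert-butyldimethylsilyloxy)but-2-yn-1-ol
Conditions: NaH (1.0 equiv), THF, 0 °C to rt; TBSCl (1.0 equiv)
Reagents that add atoms: tert-butyldimethylsilyl chloride, CC(C)(C)[Si](C)(C)Cl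
Why: Monosilylation of a symmetrical diol through its mono-sodium alkoxide differentiates the two ends of the four-carbon unit.

**Step 5**
Reactants: 7 4-(tert-butyldimethylsilyloxy)but-2-yn-1-ol
Product: 9 (Z)-4-(tert-butyldimethylsilyloxy)-2-iodobut-2-en-1-ol, via vinylstannane 8 (not isolated)
Conditions: Bu3SnH, [(C5Me5)RuCl]4 (1–2 mol%), CH2Cl2, rt; then I2, 0 °C
Reagents that add atoms: iodine, II
Why: Hydroxyl-directed ruthenium-catalysed trans-hydrostannation puts tin on the alkyne carbon next to the free CH2OH with anti H/Sn addition, and iododestannylation with retention gives the (Z)-iodide in which the two CH2O groups are trans, as in the target's exocyclic alkene.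

**Step 6**
Reactants: 5 tert-butyldimethyl{(1R)-1-[(2S)-2-methyloxiran-2-yl]prop-2-enyloxy}silane; 9 (Z)-4-(tert-butyldimethylsilyloxy)-2-iodobut-2-en-1-ol
Product: 11 (2E)-4-(tert-butyldimethylsilyloxy)-2-{(3R)-3-(tert-butyldimethylsilyloxy)-3-[(2S)-2-methyloxiran-2-yl]propyl}but-2-en-1-ol, via alkylborane 10 (not isolated)
Conditions: 9-BBN, THF, 0 °C to rt; then 9, Pd(dppf)Cl2 (5 mol%), AsPh3, aq Cs2CO3, DMF, rt
Reagents that add atoms: none
Why: 9-BBN adds anti-Markovnikov to the only alkene of 5, and the B-alkyl Suzuki–Miyaura coupling with the vinyl iodide proceeds with retention, so the chain is joined with the trisubstituted alkene already E while the epoxide and silyl ethers are spectators.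

**Step 7**
Reactants: 11 (2E)-4-(tert-butyldimethylsilyloxy)-2-{(3R)-3-(tert-butyldimethylsilyloxy)-3-[(2S)-2-methyloxiran-2-yl]propyl}but-2-en-1-ol; 2 vinylmagnesium bromide
Product: 12 (4S,5R,8E)-5,10-bis(tert-butyldimethylsilyloxy)-8-(hydroxymethyl)-4-methyldeca-1,8-dien-4-ol
Conditions: vinylMgBr (4 equiv), CuI (20 mol%), THF, −30 to 0 °C; then H2O
Reagents that add atoms: none
Why: Copper-catalysed Grignard opening of the 2,2-disubstituted epoxide at its CH2 terminus (SN2) installs the allyl group and frees the tertiary alcohol with its C–O bond, and so its (S)-configuration, untouched; one equivalent of Grignard is spent on the primary OH.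

**Step 8**
Reactants: 12 (4S,5R,8E)-5,10-bis(tert-butyldimethylsilyloxy)-8-(hydroxymethyl)-4-methyldeca-1,8-dien-4-ol
Product: 14 (2S,3R,6E)-2-allyl-3-(tert-butyldimethylsilyloxy)-6-[2-(tert-butyldimethylsilyloxy)ethylidene]-2-methyloxepane, via allylic tosylate 13 (not isolated)
Conditions: NaH (2.5 equiv), THF, 0 °C; TsCl (1.05 equiv), 0 °C to 40 °C
Reagents that add atoms: none
Why: Intramolecular Williamson etherification, in which the primary allylic alkoxide is tosylated selectively and the tertiary alkoxide displaces the allylic tosylate in a 7-exo-tet closure, forming the oxepane without touching either stereocentre or the alkene geometry.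

**Step 9**
Reactants: 15 2-bromopropanoyl bromide; 16 N-methylaniline
Product: 17 rac-2-bromo-N-methyl-N-phenylpropanamide
Conditions: Et3N, CH2Cl2, 0 °C to rt
Reagents that add atoms: none
Why: N-acylation of the secondary aniline by the acid bromide gives the racemic tertiary α-bromo anilide that serves as the radical precursor.

**Step 10 (key step)**
Reactants: 14 (2S,3R,6E)-2-allyl-3-(tert-butyldimethylsilyloxy)-6-[2-(tert-butyldimethylsilyloxy)ethylidene]-2-methyloxepane; 17 rac-2-bromo-N-methyl-N-phenylpropanamide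
Product: 18 (2R)-5-{(2S,3R,6E)-3-(tert-butyldimethylsilyloxy)-6-[2-(tert-butyldimethylsilyloxy)ethylidene]-2-methyloxepan-2-yl}-N,2-dimethyl-N-phenylpentanamide
Conditions: 17 (1.5 equiv), NiBr2·glyme (10 mol%), chiral 2,2'-isopropylidenebis(4-phenyl-2-oxazoline) (12 mol%), (EtO)3SiH (2 equiv), K3PO4·H2O (2 equiv), Et2O/DMA, rt
Reagents that add atoms: none
Why: Nickel hydride-catalysed enantioconvergent hydroalkylation, in which anti-Markovnikov insertion of the terminal alkene into Ni–H gives a primary alkylnickel, bromine abstraction from either enantiomer of 17 gives the same planar α-amido radical, and its capture and reductive elimination at the chiral nickel centre forms the C–C bond and sets the (R)-methyl stereocentre under catalyst control.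

**Step 11**
Reactants: 19 2-methylbut-3-yn-2-ol
Product: 20 (E)-2-methyl-4-(tributylstannyl)but-3-en-2-ol
Conditions: Bu3SnH (1.2 equiv), AIBN (cat.), toluene, 85 °C
Reagents that add atoms: tributyltin hydride, CCCC[SnH](CCCC)CCCC
Why: Radical-chain hydrostannation of the terminal alkyne puts tin on the terminal carbon and equilibrates to the thermodynamic (E)-vinylstannane.

**Step 12**
Reactants: 18 (2R)-5-{(2S,3R,6E)-3-(tert-butyldimethylsilyloxy)-6-[2-(tert-butyldimethylsilyloxy)ethylidene]-2-methyloxepan-2-yl}-N,2-dimethyl-N-phenylpentanamide; 20 (E)-2-methyl-4-(tributylstannyl)but-3-en-2-ol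
Product: 22 (3E,6R)-9-{(2S,3R,6E)-3-(tert-butyldimethylsilyloxy)-6-[2-(tert-butyldimethylsilyloxy)ethylidene]-2-methyloxepan-2-yl}-2-hydroxy-2,6-dimethylnon-3-en-5-one, via dilithio vinyl alkoxide 21 (not isolated)
Conditions: 20 (1.5 equiv), n-BuLi (3.0 equiv), THF, −78 to −30 °C; then 18, −78 °C; H2O quench at −78 °C
Reagents that add atoms: none
Why: Tin–lithium exchange with retention gives the (E)-vinyllithium as its lithium alkoxide, which acylates on the tertiary anilide to a tetrahedral adduct that holds at −78 °C and releases the (E)-enone only on quench (amide acylation of an organolithium), so over-addition and epimerisation of the α-methyl centre are avoided.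

**Step 13**
Reactants: 22 (3E,6R)-9-{(2S,3R,6E)-3-(tert-butyldimethylsilyloxy)-6-[2-(tert-butyldimethylsilyloxy)ethylidene]-2-methyloxepan-2-yl}-2-hydroxy-2,6-dimethylnon-3-en-5-one
Product: 23 (3E,6R)-2-hydroxy-9-[(2S,3R,6E)-3-hydroxy-6-(2-hydroxyethylidene)-2-methyloxepan-2-yl]-2,6-dimethylnon-3-en-5-one
Conditions: HF·pyridine, pyridine/THF, 0 °C to rt
Reagents that add atoms: none
Why: Fluoride-mediated cleavage of both silyl ethers under buffered, non-basic conditions frees the secondary and primary alcohols without epimerising the α-methyl ketone or disturbing the enone and tertiary allylic alcohol.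

**Compound list**
1 | methacrolein | CC(=C)C=O | starting material
2 | vinylmagnesium bromide | C=C[Mg]Br | starting material
3 | rac-2-methylpenta-1,4-dien-3-ol | C=CC(O)C(C)=C | intermediate
4 | (R)-1-[(S)-2-methyloxiran-2-yl]prop-2-en-1-ol | C=C[C@@H](O)[C@]1(C)CO1 | intermediate
5 | tert-butyldimethyl{(1R)-1-[(2S)-2-methyloxiran-2-yl]prop-2-enyloxy}silane | C=C[C@@H](O[Si](C)(C)C(C)(C)C)[C@]1(C)CO1 | intermediate
6 | 2-butyne-1,4-diol | OCC#CCO | starting material
7 | 4-(tert-butyldimethylsilyloxy)but-2-yn-1-ol | OCC#CCO[Si](C)(C)C(C)(C)C | intermediate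
8 | (Z)-4-(tert-butyldimethylsilyloxy)-2-(tributylstannyl)but-2-en-1-ol | OC/C([Sn](CCCC)(CCCC)CCCC)=C/CO[Si](C)(C)C(C)(C)C | intermediate
9 | (Z)-4-(tert-butyldimethylsilyloxy)-2-iodobut-2-en-1-ol | OC/C(I)=C/CO[Si](C)(C)C(C)(C)C | intermediate
10 | 9-{(3R)-3-(tert-butyldimethylsilyloxy)-3-[(2S)-2-methyloxiran-2-yl]propyl}-9-borabicyclo[3.3.1]nonane | B1(C2CCCC1CCC2)CC[C@@H](O[Si](C)(C)C(C)(C)C)[C@]3(C)CO3 | intermediate
11 | (2E)-4-(tert-butyldimethylsilyloxy)-2-{(3R)-3-(tert-butyldimethylsilyloxy)-3-[(2S)-2-methyloxiran-2-yl]propyl}but-2-en-1-ol | OC/C(CC[C@@H](O[Si](C)(C)C(C)(C)C)[C@]1(C)CO1)=C/CO[Si](C)(C)C(C)(C)C | intermediate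
12 | (4S,5R,8E)-5,10-bis(tert-butyldimethylsilyloxy)-8-(hydroxymethyl)-4-methyldeca-1,8-dien-4-ol | OC/C(CC[C@@H](O[Si](C)(C)C(C)(C)C)[C@@](C)(O)CC=C)=C/CO[Si](C)(C)C(C)(C)C | intermediate
13 | (2E)-4-(tert-butyldimethylsilyloxy)-2-[(3R,4S)-3-(tert-butyldimethylsilyloxy)-4-hydroxy-4-methylhept-6-enyl]but-2-enyl 4-methylbenzenesulfonate | Cc1ccc(cc1)S(=O)(=O)OC/C(CC[C@@H](O[Si](C)(C)C(C)(C)C)[C@@](C)(O)CC=C)=C/CO[Si](C)(C)C(C)(C)C | intermediate
14 | (2S,3R,6E)-2-allyl-3-(tert-butyldimethylsilyloxy)-6-[2-(tert-butyldimethylsilyloxy)ethylidene]-2-methyloxepane | C=CC[C@]1(C)OC/C(=C/CO[Si](C)(C)C(C)(C)C)CC[C@H]1O[Si](C)(C)C(C)(C)C | intermediate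
15 | 2-bromopropanoyl bromide | CC(Br)C(Br)=O | starting material
16 | N-methylaniline | CNc1ccccc1 | starting material
17 | rac-2-bromo-N-methyl-N-phenylpropanamide | CC(Br)C(=O)N(C)c1ccccc1 | intermediate
18 | (2R)-5-{(2S,3R,6E)-3-(tert-butyldimethylsilyloxy)-6-[2-(tert-butyldimethylsilyloxy)ethylidene]-2-methyloxepan-2-yl}-N,2-dimethyl-N-phenylpentanamide | C[C@H](CCC[C@]1(C)OC/C(=C/CO[Si](C)(C)C(C)(C)C)CC[C@H]1O[Si](C)(C)C(C)(C)C)C(=O)N(C)c1ccccc1 | intermediate
19 | 2-methylbut-3-yn-2-ol | CC(C)(O)C#C | starting material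
20 | (E)-2-methyl-4-(tributylstannyl)but-3-en-2-ol | CC(C)(O)/C=C/[Sn](CCCC)(CCCC)CCCC | intermediate
21 | lithium (E)-4-lithio-2-methylbut-3-en-2-olate | [Li]OC(C)(C)/C=C/[Li] | intermediate
22 | (3E,6R)-9-{(2S,3R,6E)-3-(tert-butyldimethylsilyloxy)-6-[2-(tert-butyldimethylsilyloxy)ethylidene]-2-methyloxepan-2-yl}-2-hydroxy-2,6-dimethylnon-3-en-5-one | C[C@H](CCC[C@]1(C)OC/C(=C/CO[Si](C)(C)C(C)(C)C)CC[C@H]1O[Si](C)(C)C(C)(C)C)C(=O)/C=C/C(C)(C)O | intermediate
23 | (3E,6R)-2-hydroxy-9-[(2S,3R,6E)-3-hydroxy-6-(2-hydroxyethylidene)-2-methyloxepan-2-yl]-2,6-dimethylnon-3-en-5-one | C[C@H](CCC[C@]1(C)OC/C(=C/CO)CC[C@H]1O)C(=O)/C=C/C(C)(C)O | target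

**Step count**
Total: 13 steps. Longest linear sequence: 9 steps (1, 2, 3, 6, 7, 8, 10, 12, 13).

**Steps most likely to fail, with fallbacks**

Step 10. The nickel hydride coupling is precedented for terminal alkenes and tertiary α-bromo anilides, but not on an alkene this hindered and functionalised. Conversion or enantiocontrol at the new methyl centre may suffer. The fallback makes the same bond from a preformed organozinc instead of from the alkene. It sets out from 14: hydroboration with 9-BBN gives 9-{3-[(2S,3R,6E)-3-(tert-butyldimethylsilyloxy)-6-[2-(tert-butyldimethylsilyloxy)ethylidene]-2-methyloxepan-2-yl]propyl}-9-borabicyclo[3.3.1]nonane F1. Iodinolysis (I2, NaOMe) gives the primary iodide (2S,3R,6E)-3-(tert-butyldimethylsilyloxy)-6-[2-(tert-butyldimethylsilyloxy)ethylidene]-2-(3-iodopropyl)-2-methyloxepane F2. Zinc insertion (Zn dust, cat. I2, DMA) gives the alkylzinc iodide {3-[(2S,3R,6E)-3-(tert-butyldimethylsilyloxy)-6-[2-(tert-butyldimethylsilyloxy)ethylidene]-2-methyloxepan-2-yl]propyl}zinc iodide F3. An enantioconvergent Negishi coupling of F3 with racemic 17 (NiCl2·glyme, chiral iPr-Pybox, DMI/THF, 0 °C) comes back to the route at 18.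

Step 12. The anilide may be enolised by the basic dilithio reagent, or its adduct may collapse early and over-add. The fallback replaces direct acylation by a reduce–add–oxidise sequence. It sets out from 18: Cp2Zr(H)Cl in THF reduces the tertiary amide to the aldehyde (2R)-5-{(2S,3R,6E)-3-(tert-butyldimethylsilyloxy)-6-[2-(tert-butyldimethylsilyloxy)ethylidene]-2-methyloxepan-2-yl}-2-methylpentanal F4. Addition of 21 at −78 °C gives the allylic diol (3E,6R)-9-{(2S,3R,6E)-3-(tert-butyldimethylsilyloxy)-6-[2-(tert-butyldimethylsilyloxy)ethylidene]-2-methyloxepan-2-yl}-2,6-dimethylnon-3-ene-2,5-diol F5 as a mixture of carbinol epimers. MnO2 in CH2Cl2 oxidises only the secondary allylic alcohol and comes back to the route at 22.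

Step 8. Closing a seven-membered ring with a hindered tertiary alkoxide may be slow, leaving the allylic tosylate open to intermolecular reaction. The fallback replaces the SN2 closure by a π-allyl closure. It sets out from 12: methyl chloroformate and pyridine acylate only the primary allylic hydroxyl to give (2E)-4-(tert-butyldimethylsilyloxy)-2-[(3R,4S)-3-(tert-butyldimethylsilyloxy)-4-hydroxy-4-methylhept-6-enyl]but-2-enyl methyl carbonate F6. Pd(PPh3)4 (zerovalent palladium) in THF at 50 °C ionises the carbonate, and the tertiary hydroxyl attacks the CH2 terminus of the allyl complex (intramolecular Tsuji–Trost etherification), coming back to the route at 14.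

**Further compounds**
F1 | step 10 | 9-{3-[(2S,3R,6E)-3-(tert-butyldimethylsilyloxy)-6-[2-(tert-butyldimethylsilyloxy)ethylidene]-2-methyloxepan-2-yl]propyl}-9-borabicyclo[3.3.1]nonane | B1(C2CCCC1CCC2)CCC[C@]3(C)OC/C(=C/CO[Si](C)(C)C(C)(C)C)CC[C@H]3O[Si](C)(C)C(C)(C)C
F2 | step 10 | (2S,3R,6E)-3-(tert-butyldimethylsilyloxy)-6-[2-(tert-butyldimethylsilyloxy)ethylidene]-2-(3-iodopropyl)-2-methyloxepane | ICCC[C@]1(C)OC/C(=C/CO[Si](C)(C)C(C)(C)C)CC[C@H]1O[Si](C)(C)C(C)(C)C
F3 | step 10 | {3-[(2S,3R,6E)-3-(tert-butyldimethylsilyloxy)-6-[2-(tert-butyldimethylsilyloxy)ethylidene]-2-methyloxepan-2-yl]propyl}zinc iodide | I[Zn]CCC[C@]1(C)OC/C(=C/CO[Si](C)(C)C(C)(C)C)CC[C@H]1O[Si](C)(C)C(C)(C)C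
F4 | step 12 | (2R)-5-{(2S,3R,6E)-3-(tert-butyldimethylsilyloxy)-6-[2-(tert-butyldimethylsilyloxy)ethylidene]-2-methyloxepan-2-yl}-2-methylpentanal | C[C@H](CCC[C@]1(C)OC/C(=C/CO[Si](C)(C)C(C)(C)C)CC[C@H]1O[Si](C)(C)C(C)(C)C)C=O
F5 | step 12 | (3E,6R)-9-{(2S,3R,6E)-3-(tert-butyldimethylsilyloxy)-6-[2-(tert-butyldimethylsilyloxy)ethylidene]-2-methyloxepan-2-yl}-2,6-dimethylnon-3-ene-2,5-diol | C[C@H](CCC[C@]1(C)OC/C(=C/CO[Si](C)(C)C(C)(C)C)CC[C@H]1O[Si](C)(C)C(C)(C)C)C(O)/C=C/C(C)(C)O
F6 | step 8 | (2E)-4-(tert-butyldimethylsilyloxy)-2-[(3R,4S)-3-(tert-butyldimethylsilyloxy)-4-hydroxy-4-methylhept-6-enyl]but-2-enyl methyl carbonate | COC(=O)OC/C(CC[C@@H](O[Si](C)(C)C(C)(C)C)[C@@](C)(O)CC=C)=C/CO[Si](C)(C)C(C)(C)C
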